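Plan
1. Atoms carry prostaglandin numbers (C1 acid carbon, ring C8–C12, C15 side-chain ketone). Retrosynthesis: C9–OH goes back to C9–B and C11=O to C11–O–Si; C5=C6 is cut by Wittig; then the ring bonds C10–C11 and C8–C9 are cut together (radical [3+2] annulation of a vinylboronate onto an acyclic α-silyloxy acid); the C7=C8 enoate and the C8=C12 alkene go back to two cross-metatheses, and C11–C12 to an Ireland–Claisen rearrangement.
2. Forward: the ω-chain alkene and an (S)-butenyl glycolate are joined, rearranged and extended to an acyclic C6–C20 acid; the cyclopentane, the only ring made, arises in step 7; the C1–C5 chain is then added, C11 and C15 are unmasked and boron becomes the C9 hydroxyl last.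
3. Enabling feature: in the cyclopentanone the C10 methylene and the C9 carbinol lie between the carbonyl carbon C11 and the methine C8. A vinyl group with boron as latent oxygen can therefore be clamped between a C11-centred radical and a C8=C7 acceptor alkene, closing ring C8–C9–C10–C11–C12.
4. Stereochemistry: C12 comes from (S)-but-3-en-2-ol by chirality transfer in the Ireland–Claisen step; C8 and C9 are set from C12 in the 5-exo ring closure; C–B becomes C–O with retention; the Z-alkene comes from the Wittig reaction.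

Key step: step 7

Remark: the silyloxy-bearing carbon (future C11) is carried as an epimer mixture from 11 to 23, which is harmless because it is planar in step 7 and ends as the ketone.

Step 1
Reactants: 1 hexanoyl chloride; 2 but-3-en-1-ylmagnesium bromide
Product: 3 dec-1-en-5-one
Conditions: Fe(acac)3 (3 mol%), THF, −78 °C
Reagents that add atoms: none
Why: Iron-catalysed acyl cross-coupling of a Grignard reagent with an acid chloride is faster than addition of the Grignard reagent to the ketone formed, so the reaction should stop at 3.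

Step 2
Reactants: 3 dec-1-en-5-one
Product: 4 2-(but-3-en-1-yl)-2-pentyl-1,3-dioxolane
Conditions: ethylene glycol, TsOH·H2O (cat.), toluene, reflux, Dean–Stark trap
Reagents that add atoms: ethylene glycol, OCCO
Why: Acid-catalysed ketalisation with azeotropic removal of water masks the C15 ketone against the enolate, hydride and ylide steps that follow, and the terminal alkene is inert.

Step 3
Reactants: 5 (S)-but-3-en-2-ol; 6 2-[(tert-butyldimethylsilyl)oxy]acetic acid
Product: 7 (2S)-but-3-en-2-yl 2-[(tert-butyldimethylsilyl)oxy]acetate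
Conditions: DCC, DMAP (cat.), CH2Cl2, 0 °C → rt
Reagents that add atoms: none
Why: Steglich esterification acylates the alcohol oxygen without touching the C–O stereocenter, so the (S) configuration is kept.

Step 4
Reactants: 7 (2S)-but-3-en-2-yl 2-[(tert-butyldimethylsilyl)oxy]acetate; 4 2-(but-3-en-1-yl)-2-pentyl-1,3-dioxolane (2 equiv)
Product: 8 (2S,3E)-6-(2-pentyl-1,3-dioxolan-2-yl)hex-3-en-2-yl 2-[(tert-butyldimethylsilyl)oxy]acetate
Conditions: second-generation Grubbs catalyst RuCl2(=CHPh)(H2IMes)(PCy3) (5 mol%), CH2Cl2, 40 °C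
Reagents that add atoms: none
Why: Olefin cross-metathesis between a readily homodimerising terminal alkene and a slowly homodimerising secondary allylic ester should give the cross product as the E isomer with the stereocenter untouched; any Z isomer is removed here because it would give the enantiomer at C12 in step 5.

Step 5
Reactants: 8 (2S,3E)-6-(2-pentyl-1,3-dioxolan-2-yl)hex-3-en-2-yl 2-[(tert-butyldimethylsilyl)oxy]acetate
Product: 11 (3R,4E)-2-[(tert-butyldimethylsilyl)oxy]-3-[2-(2-pentyl-1,3-dioxolan-2-yl)ethyl]hex-4-enoic acid (C2 epimers), via silyl ketene acetal 9 (not isolated), via trimethylsilyl ester 10 (not isolated)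
Conditions: LiN(i-Pr)2, Me3SiCl, THF, −78 °C → rt; aq. citric acid work-up
Reagents that add atoms: none
Why: Ireland–Claisen rearrangement: silyl ketene acetal 9 rearranges through a chair transition state with the carbinol methyl pseudo-equatorial, so the (S) C–O stereocenter and the E-alkene are traded suprafacially for the (R)-configured C12 and an E-propenyl group, while the C2 epimer ratio is irrelevant because that carbon becomes a planar radical in step 7.

Step 6
Reactants: 11 (3R,4E)-2-[(tert-butyldimethylsilyl)oxy]-3-[2-(2-pentyl-1,3-dioxolan-2-yl)ethyl]hex-4-enoic acid; 12 methyl acrylate (10 equiv)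
Product: 13 (3R,4E)-2-[(tert-butyldimethylsilyl)oxy]-6-methoxy-6-oxo-3-[2-(2-pentyl-1,3-dioxolan-2-yl)ethyl]hex-4-enoic acid (C2 epimers)
Conditions: second-generation Hoveyda–Grubbs catalyst RuCl2(=CH-C6H4-2-OiPr)(H2IMes) (10 mol%), CH2Cl2, 40 °C
Reagents that add atoms: none
Why: Cross-metathesis with an acrylate, which does not homodimerise, should exchange the propenyl terminus for the E-enoate with loss of propene and leave C12 untouched.

Step 7
Reactants: 13 (3R,4E)-2-[(tert-butyldimethylsilyl)oxy]-6-methoxy-6-oxo-3-[2-(2-pentyl-1,3-dioxolan-2-yl)ethyl]hex-4-enoic acid; 14 4,4,5,5-tetramethyl-2-vinyl-1,3,2-dioxaborolane (4 equiv)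
Product: 18 methyl 2-[(1S,2R,5S)-3-[(tert-butyldimethylsilyl)oxy]-2-[2-(2-pentyl-1,3-dioxolan-2-yl)ethyl]-5-(4,4,5,5-tetramethyl-1,3,2-dioxaborolan-2-yl)cyclopentyl]acetate (C3 epimers), via α-silyloxyalkyl radical 15 (not isolated), via α-boryl radical 16 (not isolated), via cyclised ester radical 17 (not isolated)
Conditions: Ir[dF(CF3)ppy]2(dtbbpy)PF6 (2 mol%), Cs2CO3 (20 mol%), DMF (0.05 M), 450 nm LEDs, rt, degassed
Reagents that add atoms: none
Why: Proposed new method: a photoredox decarboxylative radical [3+2] annulation; the excited trivalent-iridium catalyst oxidises 13 as its carboxylate, loss of CO2 leaves the nucleophilic radical 15, which adds to the CH2 end of the electron-poor vinylboronate 14 (bond C10–C11) to give 16, 16 closes onto the β-carbon of the tethered E-enoate (bond C8–C9) to give 17, and divalent iridium reduces 17 at carbon while unreacted 13 supplies the proton (radical–polar crossover, redox-neutral). The closest known reaction types are the photoredox decarboxylative Giese addition of α-oxy and α-amino acids to vinylboronic esters, the 5-exo cyclisation of α-boryl radicals and the radical [3+2] annulation of but-3-enyl radicals with electron-poor alkenes; untested is only their union on a vinylboronate, whose boron is the latent C9 hydroxyl. The one ring formed, cyclopentane C8–C9–C10–C11–C12, closes in the 5-exo-trig mode. C12 is already set and should control C8 through the chair-like transition state of hexenyl radical closure, in which its side chain lies pseudo-equatorial and the CH2CO2Me arm ends trans to it; C9 should follow the 1,5-cis preference of 1-substituted hex-5-enyl radicals, which puts boron cis to that arm; C11 forms without control and is erased in step 11. The step needs (i) addition of 15 to 14 and not to the enoate of a second molecule, secured by the excess of 14 and by the γ-branched, β-substituted enoate being a poor intermolecular acceptor, and (ii) ring closure of 16 before its reduction, secured by the absence of a hydrogen-atom donor and the low stationary concentration of divalent iridium; should 16 be reduced first, the resulting carbanion can still close by 5-exo-trig Michael addition.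

Step 8
Reactants: 18 methyl 2-[(1S,2R,5S)-3-[(tert-butyldimethylsilyl)oxy]-2-[2-(2-pentyl-1,3-dioxolan-2-yl)ethyl]-5-(4,4,5,5-tetramethyl-1,3,2-dioxaborolan-2-yl)cyclopentyl]acetate
Product: 20 2-[(1S,2R,5S)-3-[(tert-butyldimethylsilyl)oxy]-2-[2-(2-pentyl-1,3-dioxolan-2-yl)ethyl]-5-(4,4,5,5-tetramethyl-1,3,2-dioxaborolan-2-yl)cyclopentyl]acetaldehyde (C3 epimers), via aluminium hemiacetal 19 (not isolated)
Conditions: i-Bu2AlH (1.1 equiv), CH2Cl2, −78 °C; aq. KNaC4H4O6 work-up
Reagents that add atoms: none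
Why: Partial ester reduction: at −78 °C the hydride adds once and the tetrahedral aluminium hemiacetal 19 survives until work-up, so the C6 aldehyde should form without over-reduction; silyl ether, ketal and the hindered alkylboronate are inert.

Step 9
Reactants: 20 2-[(1S,2R,5S)-3-[(tert-butyldimethylsilyl)oxy]-2-[2-(2-pentyl-1,3-dioxolan-2-yl)ethyl]-5-(4,4,5,5-tetramethyl-1,3,2-dioxaborolan-2-yl)cyclopentyl]acetaldehyde; 21 (4-carboxybutyl)triphenylphosphonium bromide (3 equiv)
Product: 22 (5Z)-7-[(1S,2R,5S)-3-[(tert-butyldimethylsilyl)oxy]-2-[2-(2-pentyl-1,3-dioxolan-2-yl)ethyl]-5-(4,4,5,5-tetramethyl-1,3,2-dioxaborolan-2-yl)cyclopentyl]hept-5-enoic acid (C3 epimers)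
Conditions: NaN(SiMe3)2 (6 equiv), THF, 0 °C; then 20, −78 °C → rt; aq. NaH2PO4 work-up
Reagents that add atoms: none
Why: Wittig reaction of the unstabilised, lithium-free ylide with the aldehyde should give the Z-alkene under kinetic control, and the non-nucleophilic amide base avoids ate-complex formation at boron.

Step 10
Reactants: 22 (5Z)-7-[(1S,2R,5S)-3-[(tert-butyldimethylsilyl)oxy]-2-[2-(2-pentyl-1,3-dioxolan-2-yl)ethyl]-5-(4,4,5,5-tetramethyl-1,3,2-dioxaborolan-2-yl)cyclopentyl]hept-5-enoic acid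
Product: 23 (5Z)-7-[(1S,2R,5S)-3-hydroxy-2-(3-oxooctyl)-5-(4,4,5,5-tetramethyl-1,3,2-dioxaborolan-2-yl)cyclopentyl]hept-5-enoic acid (C3 epimers)
Conditions: 2 M aq. HCl/THF (1:3), rt
Reagents that add atoms: water, O
Why: Acid hydrolysis cleaves the secondary silyl ether and the dioxolane in one operation, while the alkyl pinacol boronate, the Z-alkene and the acid tolerate aqueous acid, so C9 stays masked as boron when the C11 hydroxyl is freed.

Step 11
Reactants: 23 (5Z)-7-[(1S,2R,5S)-3-hydroxy-2-(3-oxooctyl)-5-(4,4,5,5-tetramethyl-1,3,2-dioxaborolan-2-yl)cyclopentyl]hept-5-enoic acid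
Product: 24 (5Z)-7-[(1S,2R,5S)-3-oxo-2-(3-oxooctyl)-5-(4,4,5,5-tetramethyl-1,3,2-dioxaborolan-2-yl)cyclopentyl]hept-5-enoic acid
Conditions: Dess–Martin periodinane, CH2Cl2, 0 °C → rt
Reagents that add atoms: none
Why: Dess–Martin oxidation converts the only free alcohol (both C11 epimers) into the ketone under non-basic conditions; the C–B bond is inert to the periodinane, so C9 needs no protecting group, and C12 keeps the more stable trans arrangement next to the new ketone.

Step 12
Reactants: 24 (5Z)-7-[(1S,2R,5S)-3-oxo-2-(3-oxooctyl)-5-(4,4,5,5-tetramethyl-1,3,2-dioxaborolan-2-yl)cyclopentyl]hept-5-enoic acid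
Product: 25 (5Z)-7-[(1R,2R,5S)-5-hydroxy-3-oxo-2-(3-oxooctyl)cyclopentyl]hept-5-enoic acid (13,14-dihydro-15-keto-PGD2)
Conditions: NaBO3·4H2O (3 equiv), THF/H2O (1:1), 0 °C → rt; then aq. NaH2PO4 to pH 4–5
Reagents that add atoms: sodium perborate, [Na+].[Na+].O[B-]1(O)OO[B-](O)(O)OO1
Why: Oxidation of the alkylboronate by peroxoborate proceeds by 1,2-migration of C9 from boron to oxygen with retention, so the boron cis to the C8 chain becomes the C9 hydroxyl of the target, and the mild perborate is chosen to spare the β-hydroxy ketone that forms.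

Compound list
1 | hexanoyl chloride | CCCCCC(=O)Cl | starting material
2 | but-3-en-1-ylmagnesium bromide | C=CCC[Mg]Br | starting material
3 | dec-1-en-5-one | CCCCCC(=O)CCC=C | intermediate
4 | 2-(but-3-en-1-yl)-2-pentyl-1,3-dioxolane | CCCCCC1(CCC=C)OCCO1 | intermediate
5 | (S)-but-3-en-2-ol | C[C@H](O)C=C | starting material
6 | 2-[(tert-butyldimethylsilyl)oxy]acetic acid | CC(C)(C)[Si](C)(C)OCC(=O)O | starting material
7 | (2S)-but-3-en-2-yl 2-[(tert-butyldimethylsilyl)oxy]acetate | C[C@H](OC(=O)CO[Si](C)(C)C(C)(C)C)C=C | intermediate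
8 | (2S,3E)-6-(2-pentyl-1,3-dioxolan-2-yl)hex-3-en-2-yl 2-[(tert-butyldimethylsilyl)oxy]acetate | C[C@H](OC(=O)CO[Si](C)(C)C(C)(C)C)/C=C/CCC1(CCCCC)OCCO1 | intermediate
9 | silyl ketene acetal of 8 (O-trimethylsilyl; enol geometry not specified) | C[C@H](OC(O[Si](C)(C)C)=CO[Si](C)(C)C(C)(C)C)/C=C/CCC1(CCCCC)OCCO1 | intermediate
10 | trimethylsilyl ester of acid 11 | C[Si](C)(C)OC(=O)C(O[Si](C)(C)C(C)(C)C)[C@H](CCC1(CCCCC)OCCO1)/C=C/C | intermediate
11 | (3R,4E)-2-[(tert-butyldimethylsilyl)oxy]-3-[2-(2-pentyl-1,3-dioxolan-2-yl)ethyl]hex-4-enoic acid (C2 epimers) | OC(=O)C(O[Si](C)(C)C(C)(C)C)[C@H](CCC1(CCCCC)OCCO1)/C=C/C | intermediate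
12 | methyl acrylate | C=CC(=O)OC | starting material
13 | (3R,4E)-2-[(tert-butyldimethylsilyl)oxy]-6-methoxy-6-oxo-3-[2-(2-pentyl-1,3-dioxolan-2-yl)ethyl]hex-4-enoic acid (C2 epimers) | OC(=O)C(O[Si](C)(C)C(C)(C)C)[C@H](CCC1(CCCCC)OCCO1)/C=C/C(=O)OC | intermediate
14 | 4,4,5,5-tetramethyl-2-vinyl-1,3,2-dioxaborolane (vinylboronic acid pinacol ester) | C=CB1OC(C)(C)C(C)(C)O1 | starting material
15 | α-silyloxyalkyl radical from 13 after loss of CO2 (radical at C11, C12 R) | [CH](O[Si](C)(C)C(C)(C)C)[C@H](CCC1(CCCCC)OCCO1)/C=C/C(=O)OC | intermediate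
16 | open-chain α-boryl radical (radical at C9, C10–C11 bond formed) | CC1(C)OB(OC1(C)C)[CH]CC(O[Si](C)(C)C(C)(C)C)[C@H](CCC2(CCCCC)OCCO2)/C=C/C(=O)OC | intermediate
17 | cyclised ester-stabilised radical (radical at C7, ring closed) | CCCCCC1(OCCO1)CC[C@H]2C(O[Si](C)(C)C(C)(C)C)C[C@H](B3OC(C)(C)C(C)(C)O3)[C@@H]2[CH]C(=O)OC | intermediate
18 | methyl 2-[(1S,2R,5S)-3-[(tert-butyldimethylsilyl)oxy]-2-[2-(2-pentyl-1,3-dioxolan-2-yl)ethyl]-5-(4,4,5,5-tetramethyl-1,3,2-dioxaborolan-2-yl)cyclopentyl]acetate (C3 epimers; boron cis to the acetate arm, side chain trans) | CCCCCC1(OCCO1)CC[C@H]2C(O[Si](C)(C)C(C)(C)C)C[C@H](B3OC(C)(C)C(C)(C)O3)[C@@H]2CC(=O)OC | intermediate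
19 | diisobutylaluminium hemiacetal of 18 | CCCCCC1(OCCO1)CC[C@H]2C(O[Si](C)(C)C(C)(C)C)C[C@H](B3OC(C)(C)C(C)(C)O3)[C@@H]2CC(OC)O[Al](CC(C)C)CC(C)C | intermediate
20 | 2-[(1S,2R,5S)-3-[(tert-butyldimethylsilyl)oxy]-2-[2-(2-pentyl-1,3-dioxolan-2-yl)ethyl]-5-(4,4,5,5-tetramethyl-1,3,2-dioxaborolan-2-yl)cyclopentyl]acetaldehyde (C3 epimers) | CCCCCC1(OCCO1)CC[C@H]2C(O[Si](C)(C)C(C)(C)C)C[C@H](B3OC(C)(C)C(C)(C)O3)[C@@H]2CC=O | intermediate
21 | (4-carboxybutyl)triphenylphosphonium bromide | [Br-].OC(=O)CCCC[P+](c1ccccc1)(c1ccccc1)c1ccccc1 | starting material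
22 | (5Z)-7-[(1S,2R,5S)-3-[(tert-butyldimethylsilyl)oxy]-2-[2-(2-pentyl-1,3-dioxolan-2-yl)ethyl]-5-(4,4,5,5-tetramethyl-1,3,2-dioxaborolan-2-yl)cyclopentyl]hept-5-enoic acid (C3 epimers) | CCCCCC1(OCCO1)CC[C@H]2C(O[Si](C)(C)C(C)(C)C)C[C@H](B3OC(C)(C)C(C)(C)O3)[C@@H]2C/C=C\CCCC(=O)O | intermediate
23 | (5Z)-7-[(1S,2R,5S)-3-hydroxy-2-(3-oxooctyl)-5-(4,4,5,5-tetramethyl-1,3,2-dioxaborolan-2-yl)cyclopentyl]hept-5-enoic acid (C3 epimers) | CCCCCC(=O)CC[C@H]1C(O)C[C@H](B2OC(C)(C)C(C)(C)O2)[C@@H]1C/C=C\CCCC(=O)O | intermediate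
24 | (5Z)-7-[(1S,2R,5S)-3-oxo-2-(3-oxooctyl)-5-(4,4,5,5-tetramethyl-1,3,2-dioxaborolan-2-yl)cyclopentyl]hept-5-enoic acid | CCCCCC(=O)CC[C@H]1C(=O)C[C@H](B2OC(C)(C)C(C)(C)O2)[C@@H]1C/C=C\CCCC(=O)O | intermediate
25 | (5Z)-7-[(1R,2R,5S)-5-hydroxy-3-oxo-2-(3-oxooctyl)cyclopentyl]hept-5-enoic acid (13,14-dihydro-15-keto-PGD2) | CCCCCC(=O)CC[C@H]1C(=O)C[C@H](O)[C@@H]1C/C=C\CCCC(=O)O | target

Total step count: 12. Longest linear sequence: 11 steps (steps 1, 2, 4–12 from hexanoyl chloride); step 3 is a one-step side branch.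

Steps most likely to fail

1. Step 7. The α-boryl radical may be reduced and protonated before it closes the ring, or the 5-exo closure may show poor facial selectivity at C9 (a weak 1,5-cis preference). The fallback uses known chemistry, sets out from 13 and returns at 18. The acid of 13 is reduced chemoselectively (BH3·SMe2, THF, 0 °C) to the primary alcohol F1, and an Appel reaction (I2, PPh3, imidazole, CH2Cl2) gives the primary iodide F2. Radical carbonylation–cyclisation (CO 80 atm, Bu3SnH, AIBN, benzene, 80 °C) follows: the primary radical takes up CO and the acyl radical closes 5-exo-trig onto the enoate. This gives the cyclopentanone F3, in which the former acid carbon is C10 and CO is C9. Kinetic enolisation toward the C10 methylene and triflation (KN(SiMe3)2, PhNTf2, THF, −78 °C) give the enol triflate F4. Miyaura borylation (B2pin2, PdCl2(dppf), KOPh, toluene, 60 °C) gives the alkenylboronate F5. Hydrogenation (H2, Pd/C, EtOAc) from the ring face opposite the C8 acetate arm should then deliver 18 with boron cis to that arm.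

2. Step 6. Cross-metathesis at the allylically branched propenyl group may be slow and the catalyst may decompose before turnover. The fallback sets out from 11 and returns at 13. Ozonolysis (O3, CH2Cl2/MeOH, −78 °C; Me2S) cuts the propenyl group to the aldehyde acid F6, which probably rests as its lactol. A Wittig reaction with the stabilised ylide methyl (triphenylphosphoranylidene)acetate (CH2Cl2, rt) then installs the E-enoate of 13 without metathesis and under conditions mild enough to keep C12.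

3. Step 12. The freshly formed C9 hydroxyl may undergo base-promoted β-elimination (dehydration to the cyclopentenone) under the mildly basic peroxide conditions. The fallback sets out from 22 and returns at 25. Boron is oxidised first, on 22 (NaBO3·4H2O, THF/H2O), to the C9 alcohol F7. Silylation (t-BuPh2SiCl, imidazole, DMF; aqueous work-up frees the acid) gives the C9 tert-butyldiphenylsilyl ether F8. Aqueous HCl/THF removes the tert-butyldimethylsilyl ether and the dioxolane but leaves the bulkier silyl ether, giving the C11 alcohol F9. Dess–Martin oxidation gives the diketone F10. HF·pyridine (THF, pyridine buffer, 0 °C → rt) then frees the C9 hydroxyl of 25 under weakly acidic conditions.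

Further compounds
F1 | step 7 | methyl (2E,4R)-5-[(tert-butyldimethylsilyl)oxy]-6-hydroxy-4-[2-(2-pentyl-1,3-dioxolan-2-yl)ethyl]hex-2-enoate (C5 epimers) | OCC(O[Si](C)(C)C(C)(C)C)[C@H](CCC1(CCCCC)OCCO1)/C=C/C(=O)OC
F2 | step 7 | methyl (2E,4R)-5-[(tert-butyldimethylsilyl)oxy]-6-iodo-4-[2-(2-pentyl-1,3-dioxolan-2-yl)ethyl]hex-2-enoate (C5 epimers) | ICC(O[Si](C)(C)C(C)(C)C)[C@H](CCC1(CCCCC)OCCO1)/C=C/C(=O)OC
F3 | step 7 | methyl 2-[(1R,2R)-3-[(tert-butyldimethylsilyl)oxy]-5-oxo-2-[2-(2-pentyl-1,3-dioxolan-2-yl)ethyl]cyclopentyl]acetate (C3 epimers) | CCCCCC1(OCCO1)CC[C@H]2C(O[Si](C)(C)C(C)(C)C)CC(=O)[C@@H]2CC(=O)OC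
F4 | step 7 | methyl 2-[(1R,5R)-4-[(tert-butyldimethylsilyl)oxy]-5-[2-(2-pentyl-1,3-dioxolan-2-yl)ethyl]-2-{[(trifluoromethyl)sulfonyl]oxy}cyclopent-2-en-1-yl]acetate (C4 epimers) | CCCCCC1(OCCO1)CC[C@H]2C(O[Si](C)(C)C(C)(C)C)C=C(OS(=O)(=O)C(F)(F)F)[C@@H]2CC(=O)OC
F5 | step 7 | methyl 2-[(1R,5R)-4-[(tert-butyldimethylsilyl)oxy]-5-[2-(2-pentyl-1,3-dioxolan-2-yl)ethyl]-2-(4,4,5,5-tetramethyl-1,3,2-dioxaborolan-2-yl)cyclopent-2-en-1-yl]acetate (C4 epimers) | CCCCCC1(OCCO1)CC[C@H]2C(O[Si](C)(C)C(C)(C)C)C=C(B3OC(C)(C)C(C)(C)O3)[C@@H]2CC(=O)OC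
F6 | step 6 | (3S)-2-[(tert-butyldimethylsilyl)oxy]-3-formyl-5-(2-pentyl-1,3-dioxolan-2-yl)pentanoic acid (C2 epimers; open form of the lactol) | OC(=O)C(O[Si](C)(C)C(C)(C)C)[C@H](CCC1(CCCCC)OCCO1)C=O
F7 | step 12 | (5Z)-7-[(1R,2R,5S)-3-[(tert-butyldimethylsilyl)oxy]-5-hydroxy-2-[2-(2-pentyl-1,3-dioxolan-2-yl)ethyl]cyclopentyl]hept-5-enoic acid (C3 epimers) | CCCCCC1(OCCO1)CC[C@H]2C(O[Si](C)(C)C(C)(C)C)C[C@H](O)[C@@H]2C/C=C\CCCC(=O)O
F8 | step 12 | (5Z)-7-[(1R,2R,5S)-3-[(tert-butyldimethylsilyl)oxy]-5-[(tert-butyldiphenylsilyl)oxy]-2-[2-(2-pentyl-1,3-dioxolan-2-yl)ethyl]cyclopentyl]hept-5-enoic acid (C3 epimers) | CCCCCC1(OCCO1)CC[C@H]2C(O[Si](C)(C)C(C)(C)C)C[C@H](O[Si](c3ccccc3)(c3ccccc3)C(C)(C)C)[C@@H]2C/C=C\CCCC(=O)O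
F9 | step 12 | (5Z)-7-[(1R,2R,5S)-5-[(tert-butyldiphenylsilyl)oxy]-3-hydroxy-2-(3-oxooctyl)cyclopentyl]hept-5-enoic acid (C3 epimers) | CCCCCC(=O)CC[C@H]1C(O)C[C@H](O[Si](c2ccccc2)(c2ccccc2)C(C)(C)C)[C@@H]1C/C=C\CCCC(=O)O
F10 | step 12 | (5Z)-7-[(1R,2R,5S)-5-[(tert-butyldiphenylsilyl)oxy]-3-oxo-2-(3-oxooctyl)cyclopentyl]hept-5-enoic acid | CCCCCC(=O)CC[C@H]1C(=O)C[C@H](O[Si](c2ccccc2)(c2ccccc2)C(C)(C)C)[C@@H]1C/C=C\CCCC(=O)O
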